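The benzo ring of the benzofuran is opened at C7'–C7a' (primed locants: benzofuran). That ring carries oxygen on C7', next to the fusion carbon C7a', and a carbon chain on C5': the pattern produced when the acid arm of a Stobbe half-ester acylates the free α carbon (C2) of a 3-substituted furan. In one operation the key step closes the six-membered carbocycle, aromatises it and installs the C7' oxygen (as acetate) and the C5' carbon (as ester). Its precursor is the E half-ester from dimethyl succinate and a 5-aryl-furan-3-carbaldehyde, whose aryl group is the complete, benzyl-protected (2S,3R)-dihydrobenzofuran, built by Evans aldol and acid-mediated ring closure.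

Key step: step 11

Assumption: (4-formylfuran-2-yl)boronic acid 16 is taken as a purchasable building block; a reversed-polarity replacement is given among the fallbacks.

Shorthand in names: DBF = (2S,3R)-2-(4-benzyloxy-3-methoxyphenyl)-3-(benzyloxymethyl)-7-methoxy-2,3-dihydrobenzofuran-5-yl.

Step 1
Reactants: 1 5-bromo-2-hydroxy-3-methoxybenzaldehyde
Product: 2 5-bromo-3-methoxy-2-(methoxymethoxy)benzaldehyde
Conditions: NaH, DMF, 0 °C; MOMCl, 0 °C to rt
Reagents that add atoms: chloromethyl methyl ether, COCCl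
Why: Williamson-type O-alkylation of the sodium phenoxide with the reactive α-chloro ether masks the phenol as an acetal that survives the basic steps ahead and is removed by the acid that later closes the ring.

Step 2
Reactants: 2 5-bromo-3-methoxy-2-(methoxymethoxy)benzaldehyde
Product: 4 2-[5-bromo-3-methoxy-2-(methoxymethoxy)phenyl]acetonitrile, via tosylvinyl formamide 3 (not isolated)
Conditions: TosMIC, t-BuOK, DME, −40 °C; then MeOH, 65 °C
Reagents that add atoms: tosylmethyl isocyanide, Cc1ccc(S(=O)(=O)C[N+]#[C-])cc1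
Why: In this van Leusen reductive cyanation the TosMIC anion adds to the aldehyde, the oxazoline opens to formamide 3, and methanolysis of the formyl group followed by loss of sulfinate leaves the one-carbon-homologated nitrile without touching the aryl bromide or the acetal.

Step 3
Reactants: 4 2-[5-bromo-3-methoxy-2-(methoxymethoxy)phenyl]acetonitrile
Product: 5 2-[5-bromo-3-methoxy-2-(methoxymethoxy)phenyl]acetic acid
Conditions: KOH, EtOH–H2O, reflux; then 1 M HCl to pH 4, 0 °C
Reagents that add atoms: water, O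
Why: Alkaline nitrile hydrolysis runs through the primary amide to the carboxylate under conditions to which the acetal and the electron-rich aryl bromide are inert, and the brief cold acidification spares the acetal.

Step 4
Reactants: 5 2-[5-bromo-3-methoxy-2-(methoxymethoxy)phenyl]acetic acid; 6 (S)-4-benzyloxazolidin-2-one
Product: 8 (S)-4-benzyl-3-{2-[5-bromo-3-methoxy-2-(methoxymethoxy)phenyl]acetyl}oxazolidin-2-one, via mixed pivalic anhydride 7 (not isolated)
Conditions: PivCl, Et3N, THF, −20 °C; then 6, LiCl, rt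
Reagents that add atoms: none
Why: In this N-acylation through a mixed anhydride the hindered pivaloyl carbonyl steers the oxazolidinone to the arylacetyl carbonyl, and LiCl makes the N–H acidic enough for triethylamine so that no strong base is needed.

Step 5
Reactants: 8 (S)-4-benzyl-3-{2-[5-bromo-3-methoxy-2-(methoxymethoxy)phenyl]acetyl}oxazolidin-2-one; 9 4-benzyloxy-3-methoxybenzaldehyde
Product: 11 (S)-4-benzyl-3-{(2S,3S)-3-(4-benzyloxy-3-methoxyphenyl)-2-[5-bromo-3-methoxy-2-(methoxymethoxy)phenyl]-3-hydroxypropanoyl}oxazolidin-2-one, via Z boron enolate 10 (not isolated)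
Conditions: Bu2BOTf, i-Pr2NEt, CH2Cl2, −78 to 0 °C; 9, −78 to 0 °C; then pH 7 buffer, MeOH, H2O2, 0 °C
Reagents that add atoms: none
Why: In this Evans syn aldol the Z dibutylboron enolate 10 reacts through a closed chair (Zimmerman–Traxler) transition state with the aldehyde on the enolate face away from the benzyl group of the dipole-opposed auxiliary, which sets the α carbon as S (the future C3, named R once the carbonyl is reduced) and the carbinol carbon as S, the latter being irrelevant because it is ionised in step 7.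

Step 6
Reactants: 11 syn-aldol imide
Product: 12 (1S,2R)-1-(4-benzyloxy-3-methoxyphenyl)-2-[5-bromo-3-methoxy-2-(methoxymethoxy)phenyl]propane-1,3-diol
Conditions: LiBH4, MeOH (2 equiv), THF, 0 °C
Reagents that add atoms: none
Why: Reductive cleavage of the N-acyl oxazolidinone by LiBH4 gives the primary alcohol and the recoverable auxiliary without epimerising the α-aryl centre or touching the aryl bromide.

Step 7
Reactants: 12 (1S,2R)-1-(4-benzyloxy-3-methoxyphenyl)-2-[5-bromo-3-methoxy-2-(methoxymethoxy)phenyl]propane-1,3-diol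
Product: 14 [(2S,3R)-2-(4-benzyloxy-3-methoxyphenyl)-5-bromo-7-methoxy-2,3-dihydrobenzofuran-3-yl]methanol, via free-phenol triol 13 (not isolated)
Conditions: HCl (0.5 M) in MeOH, 0 to 40 °C
Reagents that add atoms: none
Why: Acid methanolysis frees the phenol and the same acid ionises the p-alkoxybenzylic alcohol to a stabilised cation that the phenol captures in a 5-exo ring closure (SN1 cycloetherification, the phenylcoumaran closure of lignin chemistry), C3 being untouched and directing the new C2 centre trans because the reversible closure settles on the more stable (2S,3R) ring whatever the carbinol configuration.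

Step 8
Reactants: 14 [(2S,3R)-2-(4-benzyloxy-3-methoxyphenyl)-5-bromo-7-methoxy-2,3-dihydrobenzofuran-3-yl]methanol
Product: 15 (2S,3R)-2-(4-benzyloxy-3-methoxyphenyl)-3-(benzyloxymethyl)-5-bromo-7-methoxy-2,3-dihydrobenzofuran (DBF–Br)
Conditions: NaH, BnBr, n-Bu4NI (cat.), THF–DMF, 0 °C to rt
Reagents that add atoms: benzyl bromide, BrCc1ccccc1
Why: Williamson etherification of the primary alkoxide gives an ether that withstands the alkoxide, hot anhydride and hydride steps ahead and leaves together with the phenolic benzyl group in the final hydrogenation.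

Step 9
Reactants: 15 DBF–Br; 16 (4-formylfuran-2-yl)boronic acid
Product: 17 5-(DBF)furan-3-carbaldehyde
Conditions: Pd(OAc)2 (3 mol%), SPhos (6 mol%), K3PO4, THF–H2O, 40 °C
Reagents that add atoms: none
Why: In this Suzuki–Miyaura coupling a bulky electron-rich biarylphosphine makes oxidative addition to the electron-rich aryl bromide and transmetalation fast enough at 40 °C to outrun protodeboronation of the 2-furylboronic acid, and the boron position fixes the aryl group on the furan α carbon remote from the formyl group.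

Step 10
Reactants: 17 5-(DBF)furan-3-carbaldehyde; 18 dimethyl succinate
Product: 20 (E)-4-[5-(DBF)furan-3-yl]-3-(methoxycarbonyl)but-3-enoic acid, via paraconate lactone 19 (not isolated)
Conditions: t-BuOK, t-BuOH, 50 °C; then 1 M HCl to pH 3, 0 °C
Reagents that add atoms: none
Why: In this Stobbe condensation the succinate enolate adds to the non-enolisable aldehyde, the alkoxide lactonises onto the distal ester to give 19, and irreversible E1cB opening leaves the carboxylate on the CH2 arm and the ester conjugated, with the furan trans to the ester (E) for steric reasons.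

Step 11
Reactants: 20 (E)-4-[5-(DBF)furan-3-yl]-3-(methoxycarbonyl)but-3-enoic acid
Product: 23 methyl 7-acetoxy-2-(DBF)benzofuran-5-carboxylate, via mixed acetic anhydride 21 (not isolated), via 7'-phenol 22 (not isolated)
Conditions: Ac2O, NaOAc, 130 °C
Reagents that add atoms: acetic anhydride, CC(=O)OC(C)=O
Why: Acetic anhydride turns the free acid of 20 into mixed anhydride 21, which acylates furan C2 (the only free α carbon, next to the side chain) either directly as a Friedel–Crafts acylation or, after loss of acetic acid, as the dienylketene in a 6π electrocyclisation, forming C7'–C7a'. The ring closes in the 6-exo-trig mode at the acyl carbon (carbonyl oxygen outside the ring), the furan C2–C3 bond becoming the ring fusion, and the resulting cyclohexadienone enolises to phenol 22, which is acetylated in the flask. The closest known reaction type is the Stobbe half-ester cyclisation that converts aryl, thienyl and furyl aldehyde adducts into acetoxy-arene carboxylates. No stereocentre is formed, and C2 and C3 of the dihydrobenzofuran are remote and not enolisable, so they are not at risk in the acetate-buffered medium. The step needs acylation at furan C2 and not at C4: closure at C4 would give an o-quinoid isobenzofuran, C2 is the more nucleophilic α position, and the E alkene holds the CH2CO2H arm on the furan side, so the 7'-oxygen, 5'-ester pattern follows directly.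

Step 12
Reactants: 23 methyl 7-acetoxy-2-(DBF)benzofuran-5-carboxylate
Product: 24 2-(DBF)-5-(hydroxymethyl)benzofuran-7-ol
Conditions: LiAlH4, THF, 0 °C to rt
Reagents that add atoms: none
Why: Hydride reduction takes the methyl ester to the benzylic alcohol and cleaves the aryl acetate in the same operation, while the benzyl ethers and both oxygen heterocycles are inert.

Step 13
Reactants: 24 2-(DBF)-5-(hydroxymethyl)benzofuran-7-ol
Product: 25 [2-(DBF)-7-methoxybenzofuran-5-yl]methanol
Conditions: MeI, K2CO3, acetone, 50 °C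
Reagents that add atoms: iodomethane, CI
Why: Carbonate deprotonates only the phenol and not the benzylic alcohol, so the Williamson O-methylation is chemoselective for the C7' oxygen.

Step 14
Reactants: 25 [2-(DBF)-7-methoxybenzofuran-5-yl]methanol
Product: 27 ethyl (E)-3-[2-(DBF)-7-methoxybenzofuran-5-yl]prop-2-enoate, via benzofuran-5-carbaldehyde 26 (not isolated)
Conditions: MnO2, Ph3P=CHCO2Et, CH2Cl2, 40 °C
Reagents that add atoms: ethyl (triphenylphosphoranylidene)acetate, CCOC(=O)C=P(c1ccccc1)(c1ccccc1)c1ccccc1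
Why: In this tandem oxidation–Wittig reaction MnO2 oxidises the benzylic alcohol to aldehyde 26, which the stabilised ylide already present traps at once as the E enoate, adding the two missing chain carbons.

Step 15
Reactants: 27 ethyl (E)-3-[2-(DBF)-7-methoxybenzofuran-5-yl]prop-2-enoate
Product: 28 ethyl 3-{2-[(2S,3R)-2-(4-hydroxy-3-methoxyphenyl)-3-(hydroxymethyl)-7-methoxy-2,3-dihydrobenzofuran-5-yl]-7-methoxybenzofuran-5-yl}propanoate
Conditions: H2 (1 atm), 10% Pd/C, EtOAc–EtOH, rt
Reagents that add atoms: none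
Why: Heterogeneous hydrogenation saturates the conjugated alkene and hydrogenolyses both benzyl ethers, while the aromatic benzofuran and the cyclic benzylic aryl ether of the dihydrobenzofuran should survive at ambient pressure in neutral solvent when the reaction is stopped at complete debenzylation.

Step 16
Reactants: 28 ethyl 3-{2-[(2S,3R)-2-(4-hydroxy-3-methoxyphenyl)-3-(hydroxymethyl)-7-methoxy-2,3-dihydrobenzofuran-5-yl]-7-methoxybenzofuran-5-yl}propanoate
Product: 29 4-{(2S,3R)-3-(hydroxymethyl)-5-[5-(3-hydroxypropyl)-7-methoxybenzofuran-2-yl]-7-methoxy-2,3-dihydrobenzofuran-2-yl}-2-methoxyphenol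
Conditions: LiAlH4, THF, 0 °C to rt
Reagents that add atoms: none
Why: Hydride reduction of the saturated ethyl ester gives the 3-hydroxypropyl chain, the phenoxide and alkoxide formed in the flask only consuming extra hydride, and no stereocentre is affected.

Compound list

1 | 5-bromo-2-hydroxy-3-methoxybenzaldehyde | COc1cc(Br)cc(C=O)c1O | starting material
2 | 5-bromo-3-methoxy-2-(methoxymethoxy)benzaldehyde | COCOc1c(OC)cc(Br)cc1C=O | intermediate
3 | N-{2-[5-bromo-3-methoxy-2-(methoxymethoxy)phenyl]-1-[(4-methylphenyl)sulfonyl]ethenyl}formamide | COCOc1c(OC)cc(Br)cc1C=C(NC=O)S(=O)(=O)c1ccc(C)cc1 | intermediate (not isolated)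
4 | 2-[5-bromo-3-methoxy-2-(methoxymethoxy)phenyl]acetonitrile | COCOc1c(OC)cc(Br)cc1CC#N | intermediate
5 | 2-[5-bromo-3-methoxy-2-(methoxymethoxy)phenyl]acetic acid | COCOc1c(OC)cc(Br)cc1CC(=O)O | intermediate
6 | (S)-4-benzyloxazolidin-2-one | O=C1N[C@@H](Cc2ccccc2)CO1 | starting material
7 | 2-[5-bromo-3-methoxy-2-(methoxymethoxy)phenyl]acetic 2,2-dimethylpropanoic anhydride | COCOc1c(OC)cc(Br)cc1CC(=O)OC(=O)C(C)(C)C | intermediate (not isolated)
8 | (S)-4-benzyl-3-{2-[5-bromo-3-methoxy-2-(methoxymethoxy)phenyl]acetyl}oxazolidin-2-one | COCOc1c(OC)cc(Br)cc1CC(=O)N1C(=O)OC[C@@H]1Cc1ccccc1 | intermediate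
9 | 4-benzyloxy-3-methoxybenzaldehyde | COc1cc(C=O)ccc1OCc1ccccc1 | starting material
10 | (S)-4-benzyl-3-{(Z)-2-[5-bromo-3-methoxy-2-(methoxymethoxy)phenyl]-1-[(dibutylboranyl)oxy]ethenyl}oxazolidin-2-one | CCCCB(CCCC)O/C(=C\c1cc(Br)cc(OC)c1OCOC)N1C(=O)OC[C@@H]1Cc1ccccc1 | intermediate (not isolated)
11 | (S)-4-benzyl-3-{(2S,3S)-3-(4-benzyloxy-3-methoxyphenyl)-2-[5-bromo-3-methoxy-2-(methoxymethoxy)phenyl]-3-hydroxypropanoyl}oxazolidin-2-one | O=C(N1C(=O)OC[C@@H]1Cc1ccccc1)[C@@H](c1cc(Br)cc(OC)c1OCOC)[C@H](O)c1ccc(OCc2ccccc2)c(OC)c1 | intermediate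
12 | (1S,2R)-1-(4-benzyloxy-3-methoxyphenyl)-2-[5-bromo-3-methoxy-2-(methoxymethoxy)phenyl]propane-1,3-diol | OC[C@@H](c1cc(Br)cc(OC)c1OCOC)[C@H](O)c1ccc(OCc2ccccc2)c(OC)c1 | intermediate
13 | (1S,2R)-1-(4-benzyloxy-3-methoxyphenyl)-2-(5-bromo-2-hydroxy-3-methoxyphenyl)propane-1,3-diol | OC[C@@H](c1cc(Br)cc(OC)c1O)[C@H](O)c1ccc(OCc2ccccc2)c(OC)c1 | intermediate (not isolated)
14 | [(2S,3R)-2-(4-benzyloxy-3-methoxyphenyl)-5-bromo-7-methoxy-2,3-dihydrobenzofuran-3-yl]methanol | COc1cc([C@H]2Oc3c(OC)cc(Br)cc3[C@@H]2CO)ccc1OCc1ccccc1 | intermediate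
15 | (2S,3R)-2-(4-benzyloxy-3-methoxyphenyl)-3-(benzyloxymethyl)-5-bromo-7-methoxy-2,3-dihydrobenzofuran (DBF–Br) | COc1cc([C@H]2Oc3c(OC)cc(Br)cc3[C@@H]2COCc2ccccc2)ccc1OCc1ccccc1 | intermediate
16 | (4-formylfuran-2-yl)boronic acid | OB(O)c1cc(C=O)co1 | starting material
17 | 5-[(2S,3R)-2-(4-benzyloxy-3-methoxyphenyl)-3-(benzyloxymethyl)-7-methoxy-2,3-dihydrobenzofuran-5-yl]furan-3-carbaldehyde | COc1cc([C@H]2Oc3c(OC)cc(-c4cc(C=O)co4)cc3[C@@H]2COCc2ccccc2)ccc1OCc1ccccc1 | intermediate
18 | dimethyl succinate | COC(=O)CCC(=O)OC | starting material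
19 | methyl 2-[5-(DBF)furan-3-yl]-5-oxotetrahydrofuran-3-carboxylate (diastereomers at the lactone ring) | COc1cc([C@H]2Oc3c(OC)cc(-c4cc(C5OC(=O)CC5C(=O)OC)co4)cc3[C@@H]2COCc2ccccc2)ccc1OCc1ccccc1 | intermediate (not isolated)
20 | (E)-4-{5-[(2S,3R)-2-(4-benzyloxy-3-methoxyphenyl)-3-(benzyloxymethyl)-7-methoxy-2,3-dihydrobenzofuran-5-yl]furan-3-yl}-3-(methoxycarbonyl)but-3-enoic acid | COc1cc([C@H]2Oc3c(OC)cc(-c4cc(/C=C(\CC(=O)O)C(=O)OC)co4)cc3[C@@H]2COCc2ccccc2)ccc1OCc1ccccc1 | intermediate
21 | acetic (E)-4-[5-(DBF)furan-3-yl]-3-(methoxycarbonyl)but-3-enoic anhydride | COc1cc([C@H]2Oc3c(OC)cc(-c4cc(/C=C(\CC(=O)OC(C)=O)C(=O)OC)co4)cc3[C@@H]2COCc2ccccc2)ccc1OCc1ccccc1 | intermediate (not isolated)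
22 | methyl 2-(DBF)-7-hydroxybenzofuran-5-carboxylate | COc1cc([C@H]2Oc3c(OC)cc(-c4cc5cc(C(=O)OC)cc(O)c5o4)cc3[C@@H]2COCc2ccccc2)ccc1OCc1ccccc1 | intermediate (not isolated)
23 | methyl 7-acetoxy-2-[(2S,3R)-2-(4-benzyloxy-3-methoxyphenyl)-3-(benzyloxymethyl)-7-methoxy-2,3-dihydrobenzofuran-5-yl]benzofuran-5-carboxylate | COc1cc([C@H]2Oc3c(OC)cc(-c4cc5cc(C(=O)OC)cc(OC(C)=O)c5o4)cc3[C@@H]2COCc2ccccc2)ccc1OCc1ccccc1 | intermediate
24 | 2-(DBF)-5-(hydroxymethyl)benzofuran-7-ol | COc1cc([C@H]2Oc3c(OC)cc(-c4cc5cc(CO)cc(O)c5o4)cc3[C@@H]2COCc2ccccc2)ccc1OCc1ccccc1 | intermediate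
25 | [2-(DBF)-7-methoxybenzofuran-5-yl]methanol | COc1cc([C@H]2Oc3c(OC)cc(-c4cc5cc(CO)cc(OC)c5o4)cc3[C@@H]2COCc2ccccc2)ccc1OCc1ccccc1 | intermediate
26 | 2-(DBF)-7-methoxybenzofuran-5-carbaldehyde | COc1cc([C@H]2Oc3c(OC)cc(-c4cc5cc(C=O)cc(OC)c5o4)cc3[C@@H]2COCc2ccccc2)ccc1OCc1ccccc1 | intermediate (not isolated)
27 | ethyl (E)-3-[2-(DBF)-7-methoxybenzofuran-5-yl]prop-2-enoate | COc1cc([C@H]2Oc3c(OC)cc(-c4cc5cc(/C=C/C(=O)OCC)cc(OC)c5o4)cc3[C@@H]2COCc2ccccc2)ccc1OCc1ccccc1 | intermediate
28 | ethyl 3-{2-[(2S,3R)-2-(4-hydroxy-3-methoxyphenyl)-3-(hydroxymethyl)-7-methoxy-2,3-dihydrobenzofuran-5-yl]-7-methoxybenzofuran-5-yl}propanoate | COc1cc([C@H]2Oc3c(OC)cc(-c4cc5cc(CCC(=O)OCC)cc(OC)c5o4)cc3[C@@H]2CO)ccc1O | intermediate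
29 | 4-{(2S,3R)-3-(hydroxymethyl)-5-[5-(3-hydroxypropyl)-7-methoxybenzofuran-2-yl]-7-methoxy-2,3-dihydrobenzofuran-2-yl}-2-methoxyphenol | COc1cc([C@H]2Oc3c(OC)cc(-c4cc5cc(CCCO)cc(OC)c5o4)cc3[C@@H]2CO)ccc1O | target

Total step count: 16. Longest linear sequence: 16 steps (1 to 29); 6, 9, 16 and 18 are bought and enter directly.

Steps most likely to fail

Step 11. The thermal acylation may be outrun by decomposition: acetolysis or ionisation at the benzylic C2–O bond of the dihydrobenzofuran in hot anhydride, enol-lactone formation from the mixed anhydride, or a Z half-ester fraction that cannot reach the furan. The fallback sets out from 15 and comes back at 25, building the benzofuran by alkyne coupling and heteroannulation instead. Sonogashira coupling of 15 with trimethylsilylacetylene (Pd(PPh3)2Cl2, CuI, Et3N, DMF, 80 °C) should give [(DBF)ethynyl]trimethylsilane F1, and K2CO3 in MeOH the terminal alkyne (2S,3R)-2-(4-benzyloxy-3-methoxyphenyl)-3-(benzyloxymethyl)-5-ethynyl-7-methoxy-2,3-dihydrobenzofuran F2. Coupling of F2 with purchased methyl 4-hydroxy-3-iodo-5-methoxybenzoate (Pd(PPh3)2Cl2, CuI, Et3N, DMF, 70 °C) is followed in the flask by 5-endo-dig attack of the phenol on the alkyne and should give methyl 2-(DBF)-7-methoxybenzofuran-5-carboxylate F3. LiAlH4 in THF reduces F3 to 25.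

Step 9. The 2-furylboronic acid may lose boron by protonolysis faster than it transmetalates, leaving unreacted bromide. The fallback sets out from 15 and comes back at 17 with the polarity reversed. Miyaura borylation of 15 (B2pin2, Pd(dppf)Cl2, KOAc, dioxane, 90 °C) should give the stable boronate 2-(DBF)-4,4,5,5-tetramethyl-1,3,2-dioxaborolane F4. Furan-3-carbaldehyde is brominated (Br2, AlCl3, CH2Cl2, 0 °C) at C5, the α position not deactivated by conjugation with the formyl group, to 5-bromofuran-3-carbaldehyde F5. Suzuki coupling of F4 with F5 (Pd(dppf)Cl2, K2CO3, dioxane–H2O, 80 °C) gives 17.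

Step 10. Enolate addition to the electron-rich heteroaryl aldehyde may be slow enough for base-induced disproportionation of the aldehyde, ester exchange and partial Z-alkene formation to compete. The fallback sets out from 17 and comes back at 20. Horner–Wadsworth–Emmons olefination of 17 with dimethyl 2-(dimethoxyphosphoryl)butanedioate (NaH, THF, 0 °C to rt) should give dimethyl (E)-2-{[5-(DBF)furan-3-yl]methylidene}butanedioate F6. One equivalent of LiOH in THF–H2O at 0 °C then hydrolyses the unconjugated, unhindered CH2CO2Me ester faster than the conjugated one, giving 20.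

Further compounds

F1 | step 11 | [(DBF)ethynyl]trimethylsilane | COc1cc([C@H]2Oc3c(OC)cc(C#C[Si](C)(C)C)cc3[C@@H]2COCc2ccccc2)ccc1OCc1ccccc1
F2 | step 11 | (2S,3R)-2-(4-benzyloxy-3-methoxyphenyl)-3-(benzyloxymethyl)-5-ethynyl-7-methoxy-2,3-dihydrobenzofuran | COc1cc([C@H]2Oc3c(OC)cc(C#C)cc3[C@@H]2COCc2ccccc2)ccc1OCc1ccccc1
F3 | step 11 | methyl 2-(DBF)-7-methoxybenzofuran-5-carboxylate | COc1cc([C@H]2Oc3c(OC)cc(-c4cc5cc(C(=O)OC)cc(OC)c5o4)cc3[C@@H]2COCc2ccccc2)ccc1OCc1ccccc1
F4 | step 9 | 2-(DBF)-4,4,5,5-tetramethyl-1,3,2-dioxaborolane | COc1cc([C@H]2Oc3c(OC)cc(B4OC(C)(C)C(C)(C)O4)cc3[C@@H]2COCc2ccccc2)ccc1OCc1ccccc1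
F5 | step 9 | 5-bromofuran-3-carbaldehyde | O=Cc1coc(Br)c1
F6 | step 10 | dimethyl (E)-2-{[5-(DBF)furan-3-yl]methylidene}butanedioate | COc1cc([C@H]2Oc3c(OC)cc(-c4cc(/C=C(\CC(=O)OC)C(=O)OC)co4)cc3[C@@H]2COCc2ccccc2)ccc1OCc1ccccc1
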